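## Retrosynthetic overview

- **Feature:** with the ring numbered O1, O2, C3 (ketal), C4, C5, C6 and the acid arm C7, C8, the unit C6–C7–C8 carries oxygen on C6 and ends in the carboxyl C8. This β-oxy acid equals a terminal C6/C7 epoxide plus CO, stored as a 4-substituted oxetan-2-one.
- **Last C–C bond:** Sonogashira coupling joins the alkyne terminus of the finished dioxane to (E)-1-iodoundeca-1,10-diene, made from dec-9-en-1-ol by oxidation and Takai olefination.
- **O1–C6 bond of the 1,2-dioxane:** ozonolysis of a C3 methylidene in methanol gives a C3 methoxy hydroperoxide. It opens the (4R)-β-lactone at C6 with inversion (6S) and frees C8 as the acid. C3 is then settled by acid equilibration.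
- **Lactone and ring order:** the lactone comes from the (R)-epoxide and CO. The epoxide comes from (R)-epichlorohydrin and an allyl Grignard built from methallyl dichloride and a silylbutynyl Grignard. Rings form in the order oxirane, oxetan-2-one, 1,2-dioxane.

Key step: step 4

Assumption: descriptors follow the ring numbering above. The target is 3R,6S, with OMe and CH2CO2H cis, which is the chair with OMe axial and both carbon chains equatorial. All peroxide-bearing compounds are handled cold and on small scale.

## Route

Step 1
Reactants: 1 (4-bromobut-1-yn-1-yl)trimethylsilane; 2 3-chloro-2-(chloromethyl)prop-1-ene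
Product: 4 [6-(chloromethyl)hept-6-en-1-yn-1-yl]trimethylsilane, via butynyl Grignard 3 (not isolated)
Conditions: Mg, THF, 40 °C; then added slowly to 2 (3 equiv), Li2CuCl4 (3 mol%), THF, −20 → 0 °C
Reagents that add atoms: magnesium, [Mg] (held in intermediate 3 only)
Why: Copper-catalysed Grignard allylic substitution: the symmetric bis-allylic dichloride gives the same product by SN2 or SN2' attack, its excess and the inverse addition should stop the reaction at mono-substitution, and no stereocenter is formed.

Step 2
Reactants: 4 [6-(chloromethyl)hept-6-en-1-yn-1-yl]trimethylsilane; 5 (R)-epichlorohydrin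
Product: 7 (2R)-1-chloro-5-methylidene-10-(trimethylsilyl)dec-9-yn-2-ol, via allyl Grignard 6 (not isolated)
Conditions: Mg turnings (5 equiv), THF, 0 °C, slow addition of 4; then CuI (10 mol%), 5, THF, −40 → −10 °C; aq NH4Cl
Reagents that add atoms: magnesium, [Mg] (held in intermediate 6 only)
Why: Copper-catalysed Grignard opening of a terminal epoxide: the two CH2 termini of the 2-substituted allyl Grignard are equivalent so no allylic regioisomer can arise, attack at the unsubstituted oxirane carbon leaves the stereocenter (future C6) untouched, and cold slow formation over excess magnesium suppresses Wurtz coupling.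

Step 3
Reactants: 7 (2R)-1-chloro-5-methylidene-10-(trimethylsilyl)dec-9-yn-2-ol
Product: 8 (2R)-2-[3-methylidene-8-(trimethylsilyl)oct-7-yn-1-yl]oxirane
Conditions: NaH, THF, 0 °C → rt
Reagents that add atoms: none
Why: Intramolecular Williamson closure of a chlorohydrin: the alkoxide displaces the primary chloride, the C–O bond at the stereocenter is not broken so R is retained, and the aprotic medium spares the alkynylsilane.

Step 4
Reactants: 8 (2R)-2-[3-methylidene-8-(trimethylsilyl)oct-7-yn-1-yl]oxirane; 9 carbon monoxide
Product: 10 (4R)-4-[3-methylidene-8-(trimethylsilyl)oct-7-yn-1-yl]oxetan-2-one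
Conditions: [(salph)Al(THF)2][Co(CO)4] (2 mol%; salph = N,N'-bis(3,5-di-tert-butylsalicylidene)-1,2-phenylenediaminate), CO (60 bar), DME, 50 °C
Reagents that add atoms: none
Why: The aluminium cation binds the oxirane oxygen, [Co(CO)4]− opens the ring by SN2 attack at the unsubstituted C7, migratory insertion of CO turns the alkylcobalt into an acylcobalt (new C7–C8 bond), and the aluminium alkoxide on C6 displaces cobaltate from the acyl carbon, returning the ion pair. This is the known ring-expanding carbonylation of monosubstituted terminal epoxides to β-lactones by Lewis acid/tetracarbonylcobaltate ion pairs, applied here to a new substrate. The oxetan-2-one closes by a 4-exo-trig addition–elimination at the acylcobalt carbon. No stereocenter is created, and because the C6–O bond is never broken the (R)-epoxide should give the (R)-lactone with retention. The step needs regioselectivity for C7 over C6, secured by the terminal monosubstituted epoxide, and chemoselectivity over the π-systems, secured by the absence of any hydride source for the 1,1-disubstituted alkene and by the silyl cap on an alkyne that the saturated cobaltate anion under CO pressure has little tendency to bind. The lactone stores the C6 configuration, brings in C8 at the acid oxidation level and makes C6 electrophilic for the peroxide closure.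

Step 5
Reactants: 10 (4R)-4-[3-methylidene-8-(trimethylsilyl)oct-7-yn-1-yl]oxetan-2-one
Product: 12 (4R)-4-[3-hydroperoxy-3-methoxy-8-(trimethylsilyl)oct-7-yn-1-yl]oxetan-2-one (both C3 epimers), via carbonyl oxide 11 (not isolated)
Conditions: O3/O2, CH2Cl2/MeOH (4:1), Sudan Red 7B as end-point dye, −78 °C; N2 purge; concentration below 20 °C, no reductant; rapid silica filtration
Reagents that add atoms: ozone, [O-][O+]=O; methanol, CO
Why: Criegee ozonolysis with methanol trapping: the 1,1-disubstituted alkene reacts far faster than the silyl alkyne, the primary ozonide cleaves to formaldehyde and the dialkyl carbonyl oxide at C3, methanol adds to give the α-methoxy hydroperoxide, neutral cold methanol leaves the lactone closed, and C3 forms without control and is corrected in step 7.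

Step 6
Reactants: 12 (4R)-4-[3-hydroperoxy-3-methoxy-8-(trimethylsilyl)oct-7-yn-1-yl]oxetan-2-one (both C3 epimers)
Product: 13 [(3RS,6S)-3-methoxy-3-[5-(trimethylsilyl)pent-4-yn-1-yl]-1,2-dioxan-6-yl]acetic acid
Conditions: KOtBu (1.0 equiv), 18-crown-6 (1.0 equiv), THF (high dilution), −20 → 0 °C; then cold 0.5 M HCl to pH 3–4
Reagents that add atoms: none
Why: Proposed new method: deprotonation of the hydroperoxide (far more acidic than tert-butanol) gives a tethered peroxide anion whose backside attack on C6, anti to the strained C6–O lactone bond, is a 6-exo-tet closure, whereas attack at the acyl carbon C8 would need an eight-membered perester; alkyl–oxygen cleavage releases the ring strain, expels the carboxylate and inverts C6 from R to S, and the carboxylate salt is itself a poor partner for retro-Michael loss of the peroxide. The closest known reaction types are the invertive SN2 opening of 4-alkyl β-lactones at C4 by azide, sulfonamide and cuprate nucleophiles, and the base-mediated cyclisation of hydroperoxy ketals onto secondary sulfonates, oxetanes or epoxides to give cyclic peroxides.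

Step 7
Reactants: 13 [(3RS,6S)-3-methoxy-3-[5-(trimethylsilyl)pent-4-yn-1-yl]-1,2-dioxan-6-yl]acetic acid
Product: 14 [(3R,6S)-3-methoxy-3-[5-(trimethylsilyl)pent-4-yn-1-yl]-1,2-dioxan-6-yl]acetic acid
Conditions: camphor-10-sulfonic acid (10 mol%), MeOH (5 equiv), CH2Cl2, 0 °C → rt; chromatography, the 3S epimer resubmitted
Reagents that add atoms: methanol, CO
Why: Acid-catalysed perketal exchange: reversible loss of methanol gives the ring peroxycarbenium ion, and re-addition should settle on the chair with OMe axial (anomeric effect) and both carbon chains equatorial, which is 3R,6S, while the low methanol concentration holds back Fischer esterification and ring opening and C6 is not involved.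

Step 8
Reactants: 14 [(3R,6S)-3-methoxy-3-[5-(trimethylsilyl)pent-4-yn-1-yl]-1,2-dioxan-6-yl]acetic acid
Product: 15 [(3R,6S)-3-methoxy-3-(pent-4-yn-1-yl)-1,2-dioxan-6-yl]acetic acid
Conditions: TBAF (1.5 equiv), AcOH (1.5 equiv), THF, 0 °C → rt
Reagents that add atoms: none
Why: Fluoride-mediated protodesilylation of an alkynylsilane: buffered fluoride attacks only silicon, and the near-neutral medium avoids Kornblum–DeLaMare or retro-Michael cleavage of the dioxane.

Step 9
Reactants: 16 dec-9-en-1-ol
Product: 17 dec-9-enal
Conditions: TEMPO (10 mol%), PhI(OAc)2 (1.1 equiv), CH2Cl2, rt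
Reagents that add atoms: none
Why: Oxoammonium (TEMPO) oxidation of a primary alcohol stops at the aldehyde in anhydrous CH2Cl2 and leaves the terminal alkene alone.

Step 10
Reactants: 17 dec-9-enal
Product: 18 (1E)-1-iodoundeca-1,10-diene
Conditions: CrCl2 (6 equiv), CHI3 (2 equiv), THF/1,4-dioxane, 0 °C → rt
Reagents that add atoms: iodoform, IC(I)I
Why: Takai olefination: the gem-dichromium reagent from iodoform adds to the aldehyde and eliminates to give preferentially the (E)-vinyl iodide, the dioxane co-solvent favours E, and the isolated terminal alkene is inert.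

Step 11
Reactants: 15 [(3R,6S)-3-methoxy-3-(pent-4-yn-1-yl)-1,2-dioxan-6-yl]acetic acid; 18 (1E)-1-iodoundeca-1,10-diene
Product: 19 [(3R,6S)-3-[(6E)-hexadeca-6,15-dien-4-yn-1-yl]-3-methoxy-1,2-dioxan-6-yl]acetic acid (target)
Conditions: Pd(PPh3)4 (5 mol%), CuI (10 mol%), Et3N (5 equiv), THF, degassed, rt; pH 4 buffer work-up
Reagents that add atoms: none
Why: Sonogashira coupling: insertion of zerovalent palladium into the vinyl C–I bond and transfer of the copper acetylide keep the E geometry at room temperature, conditions of this kind are known to leave dialkyl peroxides and perketals intact, the acid rides along as its ammonium salt, and neither stereocenter is touched.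

## Compound list

| No. | Name | SMILES | Role |
|---|---|---|---|
| 1 | (4-bromobut-1-yn-1-yl)trimethylsilane | C[Si](C)(C)C#CCCBr | starting material |
| 2 | 3-chloro-2-(chloromethyl)prop-1-ene | C=C(CCl)CCl | starting material |
| 3 | [4-(trimethylsilyl)but-3-yn-1-yl]magnesium bromide | C[Si](C)(C)C#CCC[Mg]Br | intermediate |
| 4 | [6-(chloromethyl)hept-6-en-1-yn-1-yl]trimethylsilane | C[Si](C)(C)C#CCCCC(=C)CCl | intermediate |
| 5 | (R)-epichlorohydrin | ClC[C@H]1CO1 | starting material |
| 6 | [2-methylidene-7-(trimethylsilyl)hept-6-yn-1-yl]magnesium chloride | C[Si](C)(C)C#CCCCC(=C)C[Mg]Cl | intermediate |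
| 7 | (2R)-1-chloro-5-methylidene-10-(trimethylsilyl)dec-9-yn-2-ol | C[Si](C)(C)C#CCCCC(=C)CC[C@@H](O)CCl | intermediate |
| 8 | (2R)-2-[3-methylidene-8-(trimethylsilyl)oct-7-yn-1-yl]oxirane | C[Si](C)(C)C#CCCCC(=C)CC[C@@H]1CO1 | intermediate |
| 9 | carbon monoxide | [C-]#[O+] | starting material |
| 10 | (4R)-4-[3-methylidene-8-(trimethylsilyl)oct-7-yn-1-yl]oxetan-2-one | C[Si](C)(C)C#CCCCC(=C)CC[C@@H]1CC(=O)O1 | intermediate |
| 11 | C3 carbonyl oxide of the (4R)-lactone | C[Si](C)(C)C#CCCCC(=[O+][O-])CC[C@@H]1CC(=O)O1 | intermediate |
| 12 | (4R)-4-[3-hydroperoxy-3-methoxy-8-(trimethylsilyl)oct-7-yn-1-yl]oxetan-2-one, both C3 epimers | C[Si](C)(C)C#CCCCC(OC)(OO)CC[C@@H]1CC(=O)O1 | intermediate |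
| 13 | [(3RS,6S)-3-methoxy-3-[5-(trimethylsilyl)pent-4-yn-1-yl]-1,2-dioxan-6-yl]acetic acid | C[Si](C)(C)C#CCCCC1(OC)CC[C@@H](CC(=O)O)OO1 | intermediate |
| 14 | [(3R,6S)-3-methoxy-3-[5-(trimethylsilyl)pent-4-yn-1-yl]-1,2-dioxan-6-yl]acetic acid | C[Si](C)(C)C#CCCC[C@]1(OC)CC[C@@H](CC(=O)O)OO1 | intermediate |
| 15 | [(3R,6S)-3-methoxy-3-(pent-4-yn-1-yl)-1,2-dioxan-6-yl]acetic acid | C#CCCC[C@]1(OC)CC[C@@H](CC(=O)O)OO1 | intermediate |
| 16 | dec-9-en-1-ol | C=CCCCCCCCCO | starting material |
| 17 | dec-9-enal | C=CCCCCCCCC=O | intermediate |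
| 18 | (1E)-1-iodoundeca-1,10-diene | C=CCCCCCCC/C=C/I | intermediate |
| 19 | [(3R,6S)-3-[(6E)-hexadeca-6,15-dien-4-yn-1-yl]-3-methoxy-1,2-dioxan-6-yl]acetic acid | C=CCCCCCCC/C=C/C#CCCC[C@]1(OC)CC[C@@H](CC(=O)O)OO1 | target |

## Step count and risks

Total step count: 11. Longest linear sequence: 9 (steps 1–8 and 11).

**Step 6 (the labelled step).**
- Risk: intermolecular attack of the peroxide anion at the acyl carbon (perester oligomers), or enolisation and β-elimination of the lactone to an unsaturated carboxylate, may outrun the alkyl–oxygen cleavage.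
- The fallback sets out from 10, uses only known chemistry and returns at 13. The acid arm is taken down to the alcohol level so that no acidic α-hydrogen flanks the leaving group.
- LiBH4 (THF, 0 °C) reduces the lactone to (3R)-6-methylidene-11-(trimethylsilyl)undec-10-yne-1,3-diol F1.
- TBSCl/imidazole silylates the primary hydroxyl to give (3R)-1-[(tert-butyldimethylsilyl)oxy]-6-methylidene-11-(trimethylsilyl)undec-10-yn-3-ol F2.
- MsCl/Et3N gives (3R)-1-[(tert-butyldimethylsilyl)oxy]-6-methylidene-11-(trimethylsilyl)undec-10-yn-3-yl methanesulfonate F3.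
- Ozonolysis in CH2Cl2/MeOH gives (3R)-1-[(tert-butyldimethylsilyl)oxy]-6-hydroperoxy-6-methoxy-11-(trimethylsilyl)undec-10-yn-3-yl methanesulfonate F4.
- KOtBu/18-crown-6 closes the ring by the known invertive displacement of a secondary sulfonate by a hydroperoxy ketal, giving tert-butyl{2-[(6S)-3-methoxy-3-[5-(trimethylsilyl)pent-4-yn-1-yl]-1,2-dioxan-6-yl]ethoxy}dimethylsilane F5.
- Camphor-10-sulfonic acid in MeOH frees 2-[(6S)-3-methoxy-3-[5-(trimethylsilyl)pent-4-yn-1-yl]-1,2-dioxan-6-yl]ethanol F6.
- TEMPO/PhI(OAc)2 in MeCN/water oxidises F6 to acid 13.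

**Step 4 (key step).**
- Risk: binding of the alkyne to cobalt with loss of active cobaltate, isomerisation of the epoxide to the methyl ketone, or onward ring-opening polymerisation of the lactone may erode conversion.
- The fallback sets out from 8 and returns at 10, replacing substrate control by catalyst control.
- H5IO6 in THF/Et2O cleaves the epoxide to 4-methylidene-9-(trimethylsilyl)non-8-ynal F7.
- A catalytic asymmetric ketene–aldehyde [2+2] cyclocondensation then gives 10. Conditions are acetyl chloride, iPr2NEt, LiClO4 and an O-trimethylsilyl cinchona alkaloid in CH2Cl2/Et2O at −78 °C. The quinine- or quinidine-derived pseudo-enantiomer is chosen as the one that delivers 4R.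

**Step 7.**
- Risk: the thermodynamic bias at C3 may be modest, because the unwanted epimer can also place OMe axial after a ring flip. Slow esterification of the acid arm may also accompany the exchange.
- The fallback sets out from 13 and returns at 15, accepting the ester instead of avoiding it.
- TsOH in neat MeOH esterifies and equilibrates in one operation.
- Methyl [(3R,6S)-3-methoxy-3-[5-(trimethylsilyl)pent-4-yn-1-yl]-1,2-dioxan-6-yl]acetate F8 is separated on silica, where esters resolve better than acids, and its C3 epimer is recycled.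
- LiOH in THF/MeOH/water at 0 °C then removes both the methyl ester and the alkynyl silane, so step 8 is no longer needed.

## Further compounds

F1 | step 6 | (3R)-6-methylidene-11-(trimethylsilyl)undec-10-yne-1,3-diol | C[Si](C)(C)C#CCCCC(=C)CC[C@@H](O)CCO
F2 | step 6 | (3R)-1-[(tert-butyldimethylsilyl)oxy]-6-methylidene-11-(trimethylsilyl)undec-10-yn-3-ol | C[Si](C)(C)C#CCCCC(=C)CC[C@@H](O)CCO[Si](C)(C)C(C)(C)C
F3 | step 6 | (3R)-1-[(tert-butyldimethylsilyl)oxy]-6-methylidene-11-(trimethylsilyl)undec-10-yn-3-yl methanesulfonate | C[Si](C)(C)C#CCCCC(=C)CC[C@@H](OS(C)(=O)=O)CCO[Si](C)(C)C(C)(C)C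
F4 | step 6 | (3R)-1-[(tert-butyldimethylsilyl)oxy]-6-hydroperoxy-6-methoxy-11-(trimethylsilyl)undec-10-yn-3-yl methanesulfonate | C[Si](C)(C)C#CCCCC(OC)(OO)CC[C@@H](OS(C)(=O)=O)CCO[Si](C)(C)C(C)(C)C
F5 | step 6 | tert-butyl{2-[(6S)-3-methoxy-3-[5-(trimethylsilyl)pent-4-yn-1-yl]-1,2-dioxan-6-yl]ethoxy}dimethylsilane | C[Si](C)(C)C#CCCCC1(OC)CC[C@@H](CCO[Si](C)(C)C(C)(C)C)OO1
F6 | step 6 | 2-[(6S)-3-methoxy-3-[5-(trimethylsilyl)pent-4-yn-1-yl]-1,2-dioxan-6-yl]ethanol | C[Si](C)(C)C#CCCCC1(OC)CC[C@@H](CCO)OO1
F7 | step 4 | 4-methylidene-9-(trimethylsilyl)non-8-ynal | C[Si](C)(C)C#CCCCC(=C)CCC=O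
F8 | step 7 | methyl [(3R,6S)-3-methoxy-3-[5-(trimethylsilyl)pent-4-yn-1-yl]-1,2-dioxan-6-yl]acetate | C[Si](C)(C)C#CCCC[C@]1(OC)CC[C@@H](CC(=O)OC)OO1
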